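**Retrosynthetic overview**
1. Labdane numbering is used (ring A = C1–C5, C10; ring B = C5–C10). Late disconnections: C12–C13 (Negishi coupling with a (2Z)-3-iodobut-2-enoate that carries the 13Z geometry), the C2 acetate, the C8 methylene (Wittig) and C9–C11 (α′-alkylation of a ring B enone).
2. Ring A is then opened at C1–C10 and C3–C4 at once: a [3+3] annulation of an acetone 1,3-dianion equivalent (the bis-silyl dienol ether of methyl acetoacetate; its ester is removed later) onto (1R,5R)-verbenone.
3. Enabling feature: the C2 oxygen lies between two CH2 groups (C1, C3), each ending on a quaternary carbon (C10, C4) held 1,3 through C5–H. Ring B with C20, C4, C18 and C19 is the carbon skeleton of verbenone (C8 = carbonyl, C9=C10 = enone, C4 = CMe2 bridge).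
4. The cyclobutane bond C4–C7 of verbenone is not in the target. It shields one face of C10 (giving the trans ring fusion), keeps C4 as a masked tertiary cation, and is cleaved in the key step.
5. Ring order: ring B from the chiral pool (C5 comes from verbenone), ring A in step 1, then the C9 side chain, the C8 methylene and the C2 acetate.

Key step: step 1

Remark (assumption): (1R,5R)-(+)-verbenone and the silyl dienol ether 2 are taken as commercial; the verbenone is otherwise one allylic oxidation from (1R)-(+)-α-pinene. Positions in the text use labdane numbering; compound names use ring numbering.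

**Step 1**
Reactants: 1 (1R,5R)-4,6,6-trimethylbicyclo[3.1.1]hept-3-en-2-one; 2 1-methoxy-1,3-bis(trimethylsilyloxy)buta-1,3-diene
Product: 4 methyl (4aS,8aR)-1,1,4a-trimethyl-3,6-dioxodecahydronaphthalene-2-carboxylate, via Michael adduct 3 (not isolated)
Conditions: TiCl4 (2.2 equiv), CH2Cl2, −78 to −40 °C; then (CF3)2CHOH (1.1 equiv), −40 to 0 °C; H2O
Reagents that add atoms: none
Why: Proposed new method: TiCl4 activates the enone of 1 and the terminal carbon of 2 adds to the β-carbon in a vinylogous Mukaiyama–Michael addition (C1–C10); the fluoro alcohol then protonates the C8 enolate at C9 to give the Lewis-acid-bound ketone 3, in which the strained cyclobutane bond between the α-bridgehead (C7) and the CMe2 carbon (C4) breaks heterolytically, as in the known acid opening of nopinone-type ketones, to a tertiary C4 cation and a C7–C8 enolate. The titanium-chelated β-keto ester enol captures this cation through C3 (closest known types: SnCl4-mediated cyclisation of olefinic β-keto esters and Lewis-acid α-tert-alkylation of enol derivatives), which closes ring A in a 6-(enolendo) mode onto the exocyclic trigonal cation through a chair transition state. The new quaternary stereocentre C10 is set in the Michael step because the nucleophile can only approach the enone face opposite the gem-dimethyl bridge; C5 is the untouched bridgehead of 1, so the C5–C4 and C10–C1 bonds are trans on ring B and can only close to the trans-decalin, and C3 is an epimerisable centre that is removed in step 4. The step needs Michael addition before ring opening and C- rather than O-alkylation of the keto ester: the cation stays masked in the cyclobutane until the proton source regenerates the C8 carbonyl, and O-alkylation by a tertiary cation is reversible under TiCl4.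

**Step 2**
Reactants: 4 methyl (4aS,8aR)-1,1,4a-trimethyl-3,6-dioxodecahydronaphthalene-2-carboxylate
Product: 5 methyl (4aS,8aR)-1,1,4a-trimethyl-3,6-dioxo-1,2,3,4,4a,5,6,8a-octahydronaphthalene-2-carboxylate
Conditions: Pd(O2CCF3)2 (5 mol %), DMSO (10 mol %), O2 (1 atm), AcOH, 80 °C
Reagents that add atoms: none
Why: Palladium-catalysed aerobic α,β-dehydrogenation of a cyclic ketone (Pd enolate, then β-hydride elimination) can only run across C7–C6, because C9 has no β-hydrogen (C10 is quaternary) and the keto ester carbons C1 and C3 are flanked by quaternary C10 and C4, so the C6=C7 enone should form regiospecifically without touching a stereocentre.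

**Step 3**
Reactants: 5 methyl (4aS,8aR)-1,1,4a-trimethyl-3,6-dioxo-1,2,3,4,4a,5,6,8a-octahydronaphthalene-2-carboxylate; 6 tert-butyl bromoacetate
Product: 7 methyl (4aS,8aS)-5-(2-tert-butoxy-2-oxoethyl)-1,1,4a-trimethyl-3,6-dioxo-1,2,3,4,4a,5,6,8a-octahydronaphthalene-2-carboxylate (mixture at ring positions 5 and 2)
Conditions: LiN(i-Pr)2 (2.2 equiv), THF, −78 °C; then 6 (1.05 equiv), DMPU, −78 to −30 °C; AcOH
Reagents that add atoms: none
Why: Dianion alkylation: the first equivalent of base parks the β-keto ester as its unreactive enolate (which protects C2), the second removes the only kinetically accessible ketone α-proton left, at C9 (the α′-enolate of an enone, as with isophorone, since C7 is now vinylic), and this more reactive enolate is alkylated by the bromoacetate, mainly from the α face, to a C9 centre that is corrected by equilibration in step 5.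

**Step 4**
Reactants: 7 methyl (4aS,8aS)-5-(2-tert-butoxy-2-oxoethyl)-1,1,4a-trimethyl-3,6-dioxo-1,2,3,4,4a,5,6,8a-octahydronaphthalene-2-carboxylate
Product: 8 tert-butyl 2-[(4aS,8aS)-5,5,8a-trimethyl-2,7-dioxo-1,2,4a,5,6,7,8,8a-octahydronaphthalen-1-yl]acetate (mixture at ring position 1)
Conditions: LiCl (3 equiv), H2O (2 equiv), DMSO, 140 °C
Reagents that add atoms: none
Why: Krapcho dealkoxycarbonylation (chloride attack on the O-methyl group, then loss of CO2 from the β-keto carboxylate) is specific for the β-keto methyl ester, the tert-butyl ester resists SN2 dealkylation, and the reaction removes the C3 ester together with the undefined C3 centre.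

**Step 5**
Reactants: 8 tert-butyl 2-[(4aS,8aS)-5,5,8a-trimethyl-2,7-dioxo-1,2,4a,5,6,7,8,8a-octahydronaphthalen-1-yl]acetate
Product: 10 tert-butyl 2-[(1R,4aS,7R,8aS)-7-hydroxy-5,5,8a-trimethyl-2-oxodecahydronaphthalen-1-yl]acetate, via C1-epimeric hydroxy ketones 9 (not isolated)
Conditions: LiBH(s-Bu)3 (2.5 equiv), THF, −78 to −40 °C; NaOH, H2O2, 0 °C; then NaOMe (0.3 equiv), MeOH, 23 °C
Reagents that add atoms: none
Why: The bulky borohydride adds 1,4 to the β-unsubstituted cyclohexenone, and the resulting boron enolate protects C8 while the saturated C2 ketone is reduced by equatorial attack from the α face (the β face is blocked by the syn-axial methyl groups on C4 and C10), which should give the axial 2β alcohol; NaOMe then equilibrates C9, α to the regenerated ketone, to the equatorial β side chain.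

**Step 6**
Reactants: 10 tert-butyl 2-[(1R,4aS,7R,8aS)-7-hydroxy-5,5,8a-trimethyl-2-oxodecahydronaphthalen-1-yl]acetate
Product: 11 tert-butyl 2-[(1S,4aS,7R,8aS)-7-hydroxy-5,5,8a-trimethyl-2-methylidenedecahydronaphthalen-1-yl]acetate
Conditions: Ph3PCH3Br (4 equiv), KOt-Bu (3.8 equiv), toluene, 23 to 80 °C
Reagents that add atoms: methyltriphenylphosphonium bromide, C[P+](c1ccccc1)(c1ccccc1)c1ccccc1.[Br-]
Why: Wittig methylenation with excess ylide converts the hindered C8 ketone into the exocyclic methylene, the C2 alkoxide and the tert-butyl ester are inert, and C9 keeps its configuration because it is already the thermodynamic epimer under base.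

**Step 7**
Reactants: 11 tert-butyl 2-[(1S,4aS,7R,8aS)-7-hydroxy-5,5,8a-trimethyl-2-methylidenedecahydronaphthalen-1-yl]acetate
Product: 12 (2R,4aS,8S,8aS)-8-(2-hydroxyethyl)-4,4,8a-trimethyl-7-methylidenedecahydronaphthalen-2-ol
Conditions: LiAlH4 (2 equiv), THF, 0 to 23 °C; H2O, NaOH
Reagents that add atoms: none
Why: LiAlH4 reduces the tert-butyl ester to the primary alcohol at C12 without touching the 1,1-disubstituted alkene or any stereocentre.

**Step 8**
Reactants: 12 (2R,4aS,8S,8aS)-8-(2-hydroxyethyl)-4,4,8a-trimethyl-7-methylidenedecahydronaphthalen-2-ol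
Product: 13 (2R,4aS,8S,8aS)-8-(2-iodoethyl)-4,4,8a-trimethyl-7-methylidenedecahydronaphthalen-2-ol
Conditions: PPh3 (1.2 equiv), I2 (1.2 equiv), imidazole (2.5 equiv), CH2Cl2, 0 °C
Reagents that add atoms: iodine, II
Why: Appel-type iodination is selective for the primary alcohol, because the axial C2 hydroxyl flanked by two syn-axial methyl groups does not form the alkoxyphosphonium ion under these conditions.

**Step 9**
Reactants: 13 (2R,4aS,8S,8aS)-8-(2-iodoethyl)-4,4,8a-trimethyl-7-methylidenedecahydronaphthalen-2-ol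
Product: 14 (2R,4aS,8S,8aS)-8-(2-iodoethyl)-4,4,8a-trimethyl-7-methylidenedecahydronaphthalen-2-yl acetate
Conditions: Ac2O (3 equiv), Et3N, DMAP (0.2 equiv), CH2Cl2, 23 °C
Reagents that add atoms: acetic anhydride, CC(=O)OC(C)=O
Why: DMAP-catalysed acylation esterifies the hindered axial alcohol with retention at C2, and the β-branched primary iodide is stable to the tertiary amine at ambient temperature.

**Step 10**
Reactants: 15 but-2-ynoic acid; 16 2-(trimethylsilyl)ethanol
Product: 17 2-(trimethylsilyl)ethyl but-2-ynoate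
Conditions: DCC (1.1 equiv), DMAP (0.1 equiv), CH2Cl2, 0 to 23 °C
Reagents that add atoms: none
Why: Steglich esterification (carbodiimide activation, DMAP acyl transfer) gives the fluoride-cleavable ester of the ynoic acid.

**Step 11**
Reactants: 17 2-(trimethylsilyl)ethyl but-2-ynoate
Product: 18 2-(trimethylsilyl)ethyl (2Z)-3-iodobut-2-enoate
Conditions: LiI (1.5 equiv), AcOH (2 equiv), MeCN, 70 °C
Reagents that add atoms: lithium iodide, [Li+].[I-]
Why: Iodide adds to the 2-ynoate in conjugate fashion and the allenolate is protonated anti, the established hydroiodination that gives the (Z)-3-iodo-2-enoate with iodine cis to the ester.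

**Step 12**
Reactants: 14 (2R,4aS,8S,8aS)-8-(2-iodoethyl)-4,4,8a-trimethyl-7-methylidenedecahydronaphthalen-2-yl acetate; 18 2-(trimethylsilyl)ethyl (2Z)-3-iodobut-2-enoate
Product: 20 2-(trimethylsilyl)ethyl (2Z)-5-[(1S,4aS,7R,8aS)-7-acetoxy-5,5,8a-trimethyl-2-methylidenedecahydronaphthalen-1-yl]-3-methylpent-2-enoate, via alkylzinc iodide 19 (not isolated)
Conditions: Zn dust (3 equiv; activated by BrCH2CH2Br, Me3SiCl), LiCl, THF, 40 °C; then 18 (0.9 equiv), Pd(PPh3)4 (5 mol %), THF, 45 °C
Reagents that add atoms: none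
Why: Zinc inserts into the primary C–I bond and the alkylzinc iodide undergoes Negishi coupling with the alkenyl iodide with retention of the double-bond geometry, which places C12 cis to the ester (13Z) and tolerates the acetate, the ester and the exocyclic alkene.

**Step 13**
Reactants: 20 2-(trimethylsilyl)ethyl (2Z)-5-[(1S,4aS,7R,8aS)-7-acetoxy-5,5,8a-trimethyl-2-methylidenedecahydronaphthalen-1-yl]-3-methylpent-2-enoate
Product: 21 (2Z)-5-[(1S,4aS,7R,8aS)-7-acetoxy-5,5,8a-trimethyl-2-methylidenedecahydronaphthalen-1-yl]-3-methylpent-2-enoic acid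
Conditions: Bu4NF (1.5 equiv), THF, 0 to 23 °C; dilute HCl
Reagents that add atoms: none
Why: Fluoride attacks silicon and the 2-silylethyl ester fragments to the carboxylate, ethene and Me3SiF under conditions that should leave the hindered acetate, the exocyclic alkene and the Z-enoate untouched.

**Compound list**
1 | (1R,5R)-4,6,6-trimethylbicyclo[3.1.1]hept-3-en-2-one [(+)-verbenone] | CC1=CC(=O)[C@@H]2C[C@H]1C2(C)C | starting material
2 | 1-methoxy-1,3-bis(trimethylsilyloxy)buta-1,3-diene | C=C(O[Si](C)(C)C)C=C(OC)O[Si](C)(C)C | starting material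
3 | methyl 3-oxo-4-[(1R,2R,5R)-2,6,6-trimethyl-4-oxobicyclo[3.1.1]heptan-2-yl]butanoate (held as its titanium/silyl enolates until protonation) | C[C@@]1(CC(=O)CC(=O)OC)CC(=O)[C@@H]2C[C@H]1C2(C)C | intermediate (not isolated)
4 | methyl (4aS,8aR)-1,1,4a-trimethyl-3,6-dioxodecahydronaphthalene-2-carboxylate (trans-fused; keto/enol mixture at ring position 2) | O=C1CC[C@H]2C(C)(C)C(C(=O)OC)C(=O)C[C@]2(C)C1 | intermediate
5 | methyl (4aS,8aR)-1,1,4a-trimethyl-3,6-dioxo-1,2,3,4,4a,5,6,8a-octahydronaphthalene-2-carboxylate | O=C1C=C[C@H]2C(C)(C)C(C(=O)OC)C(=O)C[C@]2(C)C1 | intermediate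
6 | tert-butyl bromoacetate | CC(C)(C)OC(=O)CBr | starting material
7 | methyl (4aS,8aS)-5-(2-tert-butoxy-2-oxoethyl)-1,1,4a-trimethyl-3,6-dioxo-1,2,3,4,4a,5,6,8a-octahydronaphthalene-2-carboxylate (mixture at ring positions 5 and 2) | O=C1C=C[C@H]2C(C)(C)C(C(=O)OC)C(=O)C[C@]2(C)C1CC(=O)OC(C)(C)C | intermediate
8 | tert-butyl 2-[(4aS,8aS)-5,5,8a-trimethyl-2,7-dioxo-1,2,4a,5,6,7,8,8a-octahydronaphthalen-1-yl]acetate (mixture at ring position 1) | O=C1C=C[C@H]2C(C)(C)CC(=O)C[C@]2(C)C1CC(=O)OC(C)(C)C | intermediate
9 | tert-butyl 2-[(4aS,7R,8aS)-7-hydroxy-5,5,8a-trimethyl-2-oxodecahydronaphthalen-1-yl]acetate (epimers at ring position 1) | O=C1CC[C@H]2C(C)(C)C[C@@H](O)C[C@]2(C)C1CC(=O)OC(C)(C)C | intermediate (not isolated)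
10 | tert-butyl 2-[(1R,4aS,7R,8aS)-7-hydroxy-5,5,8a-trimethyl-2-oxodecahydronaphthalen-1-yl]acetate | O=C1CC[C@H]2C(C)(C)C[C@@H](O)C[C@]2(C)[C@H]1CC(=O)OC(C)(C)C | intermediate
11 | tert-butyl 2-[(1S,4aS,7R,8aS)-7-hydroxy-5,5,8a-trimethyl-2-methylidenedecahydronaphthalen-1-yl]acetate | C=C1CC[C@H]2C(C)(C)C[C@@H](O)C[C@]2(C)[C@H]1CC(=O)OC(C)(C)C | intermediate
12 | (2R,4aS,8S,8aS)-8-(2-hydroxyethyl)-4,4,8a-trimethyl-7-methylidenedecahydronaphthalen-2-ol | C=C1CC[C@H]2C(C)(C)C[C@@H](O)C[C@]2(C)[C@H]1CCO | intermediate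
13 | (2R,4aS,8S,8aS)-8-(2-iodoethyl)-4,4,8a-trimethyl-7-methylidenedecahydronaphthalen-2-ol | C=C1CC[C@H]2C(C)(C)C[C@@H](O)C[C@]2(C)[C@H]1CCI | intermediate
14 | (2R,4aS,8S,8aS)-8-(2-iodoethyl)-4,4,8a-trimethyl-7-methylidenedecahydronaphthalen-2-yl acetate | C=C1CC[C@H]2C(C)(C)C[C@@H](OC(C)=O)C[C@]2(C)[C@H]1CCI | intermediate
15 | but-2-ynoic acid | CC#CC(=O)O | starting material
16 | 2-(trimethylsilyl)ethanol | C[Si](C)(C)CCO | starting material
17 | 2-(trimethylsilyl)ethyl but-2-ynoate | CC#CC(=O)OCC[Si](C)(C)C | intermediate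
18 | 2-(trimethylsilyl)ethyl (2Z)-3-iodobut-2-enoate | C/C(I)=C/C(=O)OCC[Si](C)(C)C | intermediate
19 | {2-[(1S,4aS,7R,8aS)-7-acetoxy-5,5,8a-trimethyl-2-methylidenedecahydronaphthalen-1-yl]ethyl}zinc iodide | C=C1CC[C@H]2C(C)(C)C[C@@H](OC(C)=O)C[C@]2(C)[C@H]1CC[Zn]I | intermediate (not isolated)
20 | 2-(trimethylsilyl)ethyl (2Z)-5-[(1S,4aS,7R,8aS)-7-acetoxy-5,5,8a-trimethyl-2-methylidenedecahydronaphthalen-1-yl]-3-methylpent-2-enoate | C=C1CC[C@H]2C(C)(C)C[C@@H](OC(C)=O)C[C@]2(C)[C@H]1CC/C(C)=C\C(=O)OCC[Si](C)(C)C | intermediate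
21 | (2Z)-5-[(1S,4aS,7R,8aS)-7-acetoxy-5,5,8a-trimethyl-2-methylidenedecahydronaphthalen-1-yl]-3-methylpent-2-enoic acid (2β-acetoxylabda-8(17),13Z-dien-15-oic acid) | C=C1CC[C@H]2C(C)(C)C[C@@H](OC(C)=O)C[C@]2(C)[C@H]1CC/C(C)=C\C(=O)O | target

**Step count**
Total steps: 13. Longest linear sequence: 11 (steps 1–9, 12, 13); steps 10 and 11 prepare the coupling partner 18.

**Steps most likely to fail**

1. Step 1 (proposed new method). The cyclobutane may open before the Michael addition has taken place, the addition to the hindered β-carbon may be too slow, or the tertiary cation may be lost by elimination or hydride shift before ring A closes. The fallback uses separate known reactions, sets out from 1 and comes back at 4. Hosomi–Sakurai conjugate allylation of 1 (allyltrimethylsilane, TiCl4, CH2Cl2, −78 °C) should add anti to the gem-dimethyl bridge, as the documented cuprate additions to verbenone do, and give (1R,4R,5R)-4,6,6-trimethyl-4-(prop-2-en-1-yl)bicyclo[3.1.1]heptan-2-one F1. Ozonolysis (O3, then Me2S) would give 2-[(1R,2R,5R)-2,6,6-trimethyl-4-oxobicyclo[3.1.1]heptan-2-yl]acetaldehyde F2. Roskamp homologation with methyl diazoacetate and SnCl2, which leaves ketones alone, would give keto ester 3, now isolated. Me3SiI in CH2Cl2, an established reagent for opening the cyclobutane of nopinone-type ketones, would give methyl 4-[(1S,2R)-2-(2-iodopropan-2-yl)-1-methyl-5-oxocyclohexyl]-3-oxobutanoate F3. Silver-assisted intramolecular C-alkylation of the β-keto ester by the tertiary iodide (AgOSO2CF3, CH2Cl2) would then close ring A to 4.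

2. Step 3. Deprotonation may go to the wrong site (C1 of the keto ester dianion instead of C9), proton transfer may quench the enolate, or the SN2 alkylation at the neopentyl-type α′-carbon may be too slow. The fallback replaces the lithium enolate by a Lewis-acid SN1 alkylation; it sets out from 5 and comes back at 7. Soft enolisation (t-BuMe2SiOSO2CF3, Et3N, CH2Cl2) would give methyl (4aS,8aR)-3,6-bis[(tert-butyldimethylsilyl)oxy]-1,1,4a-trimethyl-1,4,4a,8a-tetrahydronaphthalene-2-carboxylate F4. ZnBr2-mediated alkylation of its cross-conjugated silyl dienol ether at C9 with tert-butyl 2-chloro-2-(phenylsulfanyl)acetate (a thionium electrophile) would give, after aqueous work-up, methyl (4aS,8aS)-5-[2-tert-butoxy-2-oxo-1-(phenylsulfanyl)ethyl]-1,1,4a-trimethyl-3,6-dioxo-1,2,3,4,4a,5,6,8a-octahydronaphthalene-2-carboxylate F5. Radical desulfurisation (Bu3SnH, AIBN, benzene, 80 °C) would give 7.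

3. Step 5. 1,2-Reduction of the enone carbonyl may compete with conjugate reduction, or the C2 ketone may be reduced incompletely or from the wrong face. The fallback keeps the β-keto ester as the protecting group for C2 instead of using the enone to protect C8; it sets out from 7 and comes back at 11. Hydrogenation of the enone (H2, Pd/C, EtOAc) followed by NaOMe equilibration would give methyl (4aS,5R,8aS)-5-(2-tert-butoxy-2-oxoethyl)-1,1,4a-trimethyl-3,6-dioxodecahydronaphthalene-2-carboxylate F6. Wittig methylenation with excess Ph3P=CH2, in which the β-keto ester is deprotonated and therefore inert, would give methyl (4aR,5S,8aS)-5-(2-tert-butoxy-2-oxoethyl)-1,1,4a-trimethyl-6-methylidene-3-oxodecahydronaphthalene-2-carboxylate F7. Krapcho dealkoxycarbonylation (LiCl, H2O, DMSO, 140 °C) would give tert-butyl 2-[(1S,4aS,8aS)-5,5,8a-trimethyl-2-methylidene-7-oxodecahydronaphthalen-1-yl]acetate F8. Reduction of the now unique ketone with LiBH(s-Bu)3 from the α face would give 11.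

**Further compounds**
F1 | step 1 | (1R,4R,5R)-4,6,6-trimethyl-4-(prop-2-en-1-yl)bicyclo[3.1.1]heptan-2-one | C[C@@]1(CC=C)CC(=O)[C@@H]2C[C@H]1C2(C)C
F2 | step 1 | 2-[(1R,2R,5R)-2,6,6-trimethyl-4-oxobicyclo[3.1.1]heptan-2-yl]acetaldehyde | C[C@@]1(CC=O)CC(=O)[C@@H]2C[C@H]1C2(C)C
F3 | step 1 | methyl 4-[(1S,2R)-2-(2-iodopropan-2-yl)-1-methyl-5-oxocyclohexyl]-3-oxobutanoate | O=C1CC[C@@H](C(C)(C)I)[C@](C)(CC(=O)CC(=O)OC)C1
F4 | step 3 | methyl (4aS,8aR)-3,6-bis[(tert-butyldimethylsilyl)oxy]-1,1,4a-trimethyl-1,4,4a,8a-tetrahydronaphthalene-2-carboxylate | C1(O[Si](C)(C)C(C)(C)C)C=C[C@H]2C(C)(C)C(C(=O)OC)=C(O[Si](C)(C)C(C)(C)C)C[C@]2(C)C=1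
F5 | step 3 | methyl (4aS,8aS)-5-[2-tert-butoxy-2-oxo-1-(phenylsulfanyl)ethyl]-1,1,4a-trimethyl-3,6-dioxo-1,2,3,4,4a,5,6,8a-octahydronaphthalene-2-carboxylate | O=C1C=C[C@H]2C(C)(C)C(C(=O)OC)C(=O)C[C@]2(C)C1C(Sc1ccccc1)C(=O)OC(C)(C)C
F6 | step 5 | methyl (4aS,5R,8aS)-5-(2-tert-butoxy-2-oxoethyl)-1,1,4a-trimethyl-3,6-dioxodecahydronaphthalene-2-carboxylate | O=C1CC[C@H]2C(C)(C)C(C(=O)OC)C(=O)C[C@]2(C)[C@H]1CC(=O)OC(C)(C)C
F7 | step 5 | methyl (4aR,5S,8aS)-5-(2-tert-butoxy-2-oxoethyl)-1,1,4a-trimethyl-6-methylidene-3-oxodecahydronaphthalene-2-carboxylate | C=C1CC[C@H]2C(C)(C)C(C(=O)OC)C(=O)C[C@]2(C)[C@H]1CC(=O)OC(C)(C)C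
F8 | step 5 | tert-butyl 2-[(1S,4aS,8aS)-5,5,8a-trimethyl-2-methylidene-7-oxodecahydronaphthalen-1-yl]acetate | C=C1CC[C@H]2C(C)(C)CC(=O)C[C@]2(C)[C@H]1CC(=O)OC(C)(C)C
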